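All runs were computed on assumed constants; scatter was added.

Each of the four new flasks gets 0.15 M of starting material and 0.225 M of reagent, so I reckon with the fraction of reagent left, f: charge less target formed, over charge.

| setting | dawn | winter | dusk | Saturday's | Thursday's | Monday's | Tuesday's |
|---|---|---|---|---|---|---|---|
| starting material | 0.15 M | 0.21 M | 0.33 M | 0.15 M (fed, over 8.0 h) | 0.15 M | 0.15 M (fed, over 8.0 h) | 0.15 M |
| reagent | 0.225 M | 0.225 M | 0.225 M | 0.225 M | 0.225 M | 0.225 M | 0.225 M (fed, over 8.0 h) |
| temperature | 0 °C | 11 °C | 0 °C |  | 5 °C | 5 °C | 5 °C |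
| remark | run made earlier | run made earlier | run made earlier | the addition at −25 °C, then warmed to 5 °C; the feed brings no volume worth counting | everything together at the start | all else is in the flask from the start; the feed brings no volume worth counting | all else is in the flask from the start; the feed brings no volume worth counting |
| time |  |  |  | 10 h | 10 h | 10 h | 10 h |

| run | time / h | target / % | side product / % | starting material / % |
|---|---|---|---|---|
| dawn | 0.500 | 2.0 | 6.3 | 89.2 |
| dawn | 1.50 | 7.0 | 16.6 | 70.3 |
| dawn | 3.00 | 11.2 | 28.5 | 50.1 |
| dawn | 4.00 | 13.8 | 34.0 | 39.7 |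
| dawn | 6.00 | 17.0 | 43.3 | 25.8 |
| dawn | 8.00 | 19.2 | 48.4 | 18.2 |
| dawn | 10.0 | 20.9 | 52.4 | 12.7 |
| winter | 0.500 | 6.3 | 21.2 | 67.3 |
| winter | 0.667 | 7.9 | 26.8 | 59.2 |
| winter | 1.00 | 10.3 | 36.1 | 45.2 |
| winter | 1.50 | 13.3 | 46.1 | 30.8 |
| winter | 2.50 | 16.1 | 57.8 | 15.8 |
| winter | 4.00 | 18.3 | 66.0 | 7.5 |
| winter | 6.00 | 19.1 | 71.8 | 3.2 |
| dusk | 0.333 | 2.1 | 4.1 | 92.1 |
| dusk | 1.00 | 5.2 | 11.6 | 78.9 |
| dusk | 1.50 | 6.5 | 16.2 | 70.5 |
| dusk | 2.50 | 10.2 | 25.4 | 55.7 |
| dusk | 4.00 | 13.0 | 34.5 | 40.8 |
| dusk | 5.00 | 14.7 | 39.5 | 32.8 |
| dusk | 6.00 | 15.9 | 43.4 | 26.9 |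

(readings scatter by 0.3 percentage points)

- what was read earlier has a scatter of 0.3 percentage points, one standard deviation
- a reading or a percentage of target counts all its forms, free or not
- a reading of starting material is of its free form alone

1. the flask with the highest share of target in target plus side product ("all alike" if they lie within 1.5 percentage points) (Saturday's / Thursday's / Monday's / Tuesday's / all alike)
2. share of target in target plus side product at the end, Saturday's
3. share of target in target plus side product at the end, Thursday's
4. share of target in target plus side product at the end, Monday's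
5. share of target in target plus side product at the end, Tuesday's

I read the runs this way: both products form in proportion to starting material, target also in proportion to reagent, using it one for one, while side product forms without reagent. Then −ln f = S·[side product], with S constant at one temperature, and starting material cancels out of the rule. From the last reading of each run:

| run | temperature | f | S |
|---|---|---|---|
| dawn | 0 °C | 0.861 | 1.91 M⁻¹ |
| dusk | 0 °C | 0.767 | 1.85 M⁻¹ |
| winter | 11 °C | 0.822 | 1.30 M⁻¹ |

Dawn and dusk differ in starting material, 0.15 M against 0.33 M, yet their readings of S lie close, and that tests the rule. Interpolating ln S by the degree gives 1.60 M⁻¹ at 5 °C: this selectivity factor, the rise in −ln f per unit of side product, is what I carry.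

With reagent at full charge the share of target would be 26.5 %. If Thursday's turned its whole charge over at that share, f would end near 0.823, so at the mean reagent I reckon 24.8 %. The rule has no term for when starting material enters, so Monday's gets the same figure.

Saturday's looks nearly the same, but I count its cold hours as idle. The first readings give a loss constant k of 0.402 h⁻¹ at 5 °C, and Saturday's has 2.00 h warm. So I reckon f near 0.902 and the share at 25.6 %, higher than my figure for Thursday's. That gap of 0.8 percentage points is smaller than the margin, but S reads larger at 0 °C than at 11 °C, so I expect what forms during the cold addition in Saturday's to widen it. I pick Saturday's.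

In Tuesday's, reagent builds up at the feed rate while starting material lasts about 1/k, so I reckon starting material meets on average about feed rate over k, 0.0699 M of reagent, which gives 10.1 %.

The forecast names Saturday's, with 27.3 % for Saturday's, 25.3 % for Thursday's, 25.5 % for Monday's and 12 % for Tuesday's, each above my figure, and says “Tuesday's starves target of reagent early”.

The flasks give 27.2 % for Saturday's, 25.0 % for Thursday's, 25.2 % for Monday's and 10.5 % for Tuesday's. At 10.0 h Saturday's still holds 42.7 % of its charge as free starting material and 92 % of its reagent. Put that f into S and side product comes to 36.7 % of the charge; Saturday's holds 34.0 %.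

    starting material + reagent → target (k = 0.400 M⁻¹ h⁻¹, Ea = 60.0 kJ mol⁻¹)
    starting material → side product (k = 0.250 h⁻¹, Ea = 81.0 kJ mol⁻¹)
    starting material + target ⇌ idle adduct, settled at all times (K = 82.0 M⁻¹, ΔH = −30.0 kJ mol⁻¹)
    (constants at 5 °C)

In Tuesday's flask with 0.38 M of reagent fed, starting material meets on average about 0.118 M, so S gives a share of 15.9 %. That flask gives 15.8 %.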